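**Retrosynthetic overview**

1. Last bond made: O1–C2 (benzylic C–O) of the oxolane. Forward, a primary hydroxyl adds 1,6 to a p-quinone methide released from an acyclic aryl keto-triol; this closes the only ring of the target and sets C2.
2. Aryl–C(=O) bond of the keto-triol: an aryllithium opens a γ-lactone carbonyl (lactone C=O becomes the aroyl ketone, lactone CH2–O becomes the free CH2OH on C3).
3. C4–CH2OH bond: lactone enolate plus formaldehyde, anti to the C3 substituent (sets C4).
4. C3–C(benzylic) bond: L-proline cross-aldol of a 4-oxobutanoate with an O-silyl 4-hydroxy-3,5-dimethoxybenzaldehyde, then reduction and lactonisation (sets C3, the only catalyst-controlled centre).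
5. Ring order: a temporary γ-butyrolactone (closed in step 2, opened in step 5), then the tetrahydrofuran (step 6).

Assumption: with the oxolane numbered O1, C2 (aryl), C3 (CH2OH), C4 (aroyl), C5, the SMILES reads (2S,3R,4S), all-trans; monomeric formaldehyde is cracked paraformaldehyde, and the lithium amides and n-BuLi are commercial solutions.

**Route**

Step 1
Reactants: 1 syringaldehyde (4-hydroxy-3,5-dimethoxybenzaldehyde)
Product: 2 4-[(tert-butyldimethylsilyl)oxy]-3,5-dimethoxybenzaldehyde
Conditions: t-BuMe2SiCl, imidazole, DMF, 23 °C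
Reagents that add atoms: tert-butyldimethylsilyl chloride, CC(C)(C)[Si](C)(C)Cl
Why: Imidazole-promoted O-silylation of the phenol, which masks the acidic OH for the enamine, enolate and aryllithium steps and later serves as the trigger of step 6; no stereocentre is formed.

Step 2
Reactants: 2 4-[(tert-butyldimethylsilyl)oxy]-3,5-dimethoxybenzaldehyde; 3 methyl 4-oxobutanoate
Product: 6 (4R)-4-[(R)-{4-[(tert-butyldimethylsilyl)oxy]-3,5-dimethoxyphenyl}(hydroxy)methyl]oxolan-2-one, via aldol aldehyde 4 (not isolated), via hydroxy ester 5 (not isolated)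
Conditions: L-proline [(S)-pyrrolidine-2-carboxylic acid] (30 mol %), 3 (2 equiv, slow addition), DMF, 4 °C; then NaBH4, MeOH, −20 °C; then pyridinium p-toluenesulfonate (cat.), CH2Cl2, 23 °C
Reagents that add atoms: none
Why: Proline-catalysed direct cross-aldol reaction (enamine catalysis, Houk–List transition state) in which the (E)-enamine of 3 adds to the Re face of the non-enolisable aldehyde 2 to give the anti aldol 4 with (3S) at the future C3 of the target, after which borohydride reduction and γ-lactonisation of 5 give 6 without touching that centre (the carbinol centre is erased in step 6, so the syn isomer is also usable).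

Step 3
Reactants: 6 (4R)-4-[(R)-{4-[(tert-butyldimethylsilyl)oxy]-3,5-dimethoxyphenyl}(hydroxy)methyl]oxolan-2-one; 7 formaldehyde (monomer)
Product: 8 (3S,4R)-4-[(R)-{4-[(tert-butyldimethylsilyl)oxy]-3,5-dimethoxyphenyl}(hydroxy)methyl]-3-(hydroxymethyl)oxolan-2-one
Conditions: LiN(iPr)2 (2.2 equiv), THF, −78 °C; CH2O (g), −78 to −40 °C; AcOH
Reagents that add atoms: none
Why: Aldol addition of the alkoxide–enolate dianion of the lactone to formaldehyde, in which the electrophile enters anti to the C4 substituent of the five-membered enolate and so sets the 3,4-trans relationship, i.e. (S) at the future C4 of the target.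

Step 4
Reactants: 9 4-bromo-2,6-dimethoxyphenol
Product: 10 (4-bromo-2,6-dimethoxyphenoxy)(tert-butyl)dimethylsilane
Conditions: t-BuMe2SiCl, imidazole, DMF, 23 °C
Reagents that add atoms: tert-butyldimethylsilyl chloride, CC(C)(C)[Si](C)(C)Cl
Why: Imidazole-promoted O-silylation of the phenol so that bromine–lithium exchange is possible; no stereocentre is formed.

Step 5
Reactants: 8 (3S,4R)-4-[(R)-{4-[(tert-butyldimethylsilyl)oxy]-3,5-dimethoxyphenyl}(hydroxy)methyl]-3-(hydroxymethyl)oxolan-2-one; 10 (4-bromo-2,6-dimethoxyphenoxy)(tert-butyl)dimethylsilane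
Product: 12 (2S,3R,4R)-1,4-bis{4-[(tert-butyldimethylsilyl)oxy]-3,5-dimethoxyphenyl}-4-hydroxy-2,3-bis(hydroxymethyl)butan-1-one, via aryllithium 11 (not isolated)
Conditions: 10 (1.3 equiv), n-BuLi, THF, −78 °C; separately 8, LiN(SiMe3)2 (2.05 equiv), THF, −78 °C, then the solution of 11, −78 °C; AcOH, −78 °C
Reagents that add atoms: none
Why: Bromine–lithium exchange followed by a single addition of aryllithium 11 to the lactone carbonyl of the pre-formed lithium dialkoxide, where the cyclic lithium hemiketalate is stable at −78 °C and gives the aryl ketone only on protonation, so there is no double addition and the two stereocentres are untouched (12 equilibrates with its cyclic hemiketals).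

Step 6
Reactants: 12 (2S,3R,4R)-1,4-bis{4-[(tert-butyldimethylsilyl)oxy]-3,5-dimethoxyphenyl}-4-hydroxy-2,3-bis(hydroxymethyl)butan-1-one
Product: 15 (4-hydroxy-3,5-dimethoxyphenyl)[(3S,4R,5S)-5-(4-hydroxy-3,5-dimethoxyphenyl)-4-(hydroxymethyl)oxolan-3-yl]methanone, via bis-phenol 13 (not isolated), via quinone methide 14 (not isolated)
Conditions: KHF2 (6 equiv), MeOH, 23 °C; evaporate; (PhO)2P(O)OH (10 mol %), 4 Å molecular sieves, MeCN, 0 to 23 °C
Reagents that add atoms: none
Why: Proposed new method: bifluoride removes both aryl silyl ethers without base (so the β-hydroxy ketone is spared retro-aldol and E1cB loss of water), the liberated 4-hydroxybenzylic alcohol 13 is ionised by the weak acid (PhO)2P(O)OH to p-quinone methide 14 (erasing the carbinol centre, so both aldol diastereomers converge), and the primary hydroxyl β to the ketone, the only nucleophile that can close a five-membered ring, adds 1,6 to C2 anti to the neighbouring CH2OH under reversible conditions to give the all-trans (2S,3R,4S) oxolane; the closest known reaction types are the acid-mediated quinone-methide cyclisation of 7-hydroxy-dibenzylbutanediol lignans to 2-aryltetrahydrofurans and phosphoric-acid-catalysed 1,6-additions to p-quinone methides made in situ, but a desilylation-triggered, catalytic oxa-1,6 ring closure on an unprotected β-hydroxy aryl ketone triol has not been shown.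

**Compound list**

1 | syringaldehyde (4-hydroxy-3,5-dimethoxybenzaldehyde) | COc1cc(C=O)cc(OC)c1O | starting material
2 | 4-[(tert-butyldimethylsilyl)oxy]-3,5-dimethoxybenzaldehyde | COc1cc(C=O)cc(OC)c1O[Si](C)(C)C(C)(C)C | intermediate
3 | methyl 4-oxobutanoate | COC(=O)CCC=O | starting material
4 | methyl (3S,4R)-4-{4-[(tert-butyldimethylsilyl)oxy]-3,5-dimethoxyphenyl}-3-formyl-4-hydroxybutanoate | COC(=O)C[C@H](C=O)[C@@H](O)c1cc(OC)c(O[Si](C)(C)C(C)(C)C)c(OC)c1 | intermediate (not isolated)
5 | methyl (3R,4R)-4-{4-[(tert-butyldimethylsilyl)oxy]-3,5-dimethoxyphenyl}-4-hydroxy-3-(hydroxymethyl)butanoate | COC(=O)C[C@H](CO)[C@@H](O)c1cc(OC)c(O[Si](C)(C)C(C)(C)C)c(OC)c1 | intermediate (not isolated)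
6 | (4R)-4-[(R)-{4-[(tert-butyldimethylsilyl)oxy]-3,5-dimethoxyphenyl}(hydroxy)methyl]oxolan-2-one | O=C1C[C@H](CO1)[C@@H](O)c2cc(OC)c(O[Si](C)(C)C(C)(C)C)c(OC)c2 | intermediate
7 | formaldehyde | C=O | starting material
8 | (3S,4R)-4-[(R)-{4-[(tert-butyldimethylsilyl)oxy]-3,5-dimethoxyphenyl}(hydroxy)methyl]-3-(hydroxymethyl)oxolan-2-one | O=C1[C@H](CO)[C@H](CO1)[C@@H](O)c2cc(OC)c(O[Si](C)(C)C(C)(C)C)c(OC)c2 | intermediate
9 | 4-bromo-2,6-dimethoxyphenol | COc1cc(Br)cc(OC)c1O | starting material
10 | (4-bromo-2,6-dimethoxyphenoxy)(tert-butyl)dimethylsilane | COc1cc(Br)cc(OC)c1O[Si](C)(C)C(C)(C)C | intermediate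
11 | {4-[(tert-butyldimethylsilyl)oxy]-3,5-dimethoxyphenyl}lithium | [Li]c1cc(OC)c(O[Si](C)(C)C(C)(C)C)c(OC)c1 | intermediate (not isolated)
12 | (2S,3R,4R)-1,4-bis{4-[(tert-butyldimethylsilyl)oxy]-3,5-dimethoxyphenyl}-4-hydroxy-2,3-bis(hydroxymethyl)butan-1-one | COc1cc(cc(OC)c1O[Si](C)(C)C(C)(C)C)C(=O)[C@H](CO)[C@H](CO)[C@@H](O)c2cc(OC)c(O[Si](C)(C)C(C)(C)C)c(OC)c2 | intermediate
13 | (2S,3R,4R)-4-hydroxy-1,4-bis(4-hydroxy-3,5-dimethoxyphenyl)-2,3-bis(hydroxymethyl)butan-1-one | COc1cc(cc(OC)c1O)C(=O)[C@H](CO)[C@H](CO)[C@@H](O)c2cc(OC)c(O)c(OC)c2 | intermediate (not isolated)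
14 | 4-[(2R,3S)-4-(4-hydroxy-3,5-dimethoxyphenyl)-2,3-bis(hydroxymethyl)-4-oxobutylidene]-2,6-dimethoxycyclohexa-2,5-dien-1-one | COc1cc(cc(OC)c1O)C(=O)[C@H](CO)[C@H](CO)C=C2C=C(OC)C(=O)C(OC)=C2 | intermediate (not isolated)
15 | (4-hydroxy-3,5-dimethoxyphenyl)[(3S,4R,5S)-5-(4-hydroxy-3,5-dimethoxyphenyl)-4-(hydroxymethyl)oxolan-3-yl]methanone | COc1cc(C(=O)[C@@H]2CO[C@H](c3cc(OC)c(O)c(OC)c3)[C@H]2CO)cc(OC)c1O | target

**Step count and risks**

Total step count: 6. Longest linear sequence: 5 steps (steps 1, 2, 3, 5, 6; step 4 is the convergent branch).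

The step most likely to fail is step 6, the new ring closure. The free β-hydroxy ketone could lose formaldehyde, the ketone oxygen could compete for the quinone methide, or methanol could cap C2. The fallback uses known chemistry and keeps the silyl ethers in place. It sets out from 12: CF3CO2H (2 equiv) in CH2Cl2 at 0 °C ionises the 4-silyloxybenzylic alcohol and the primary hydroxyl captures the cation. This is the classical acid-mediated cyclodehydration of benzylic 1,4-diols used for 2-aryltetrahydrofuran lignans, and it gives {4-[(tert-butyldimethylsilyl)oxy]-3,5-dimethoxyphenyl}[(3S,4R,5S)-5-{4-[(tert-butyldimethylsilyl)oxy]-3,5-dimethoxyphenyl}-4-(hydroxymethyl)oxolan-3-yl]methanone F1. Bu4NF buffered with AcOH (THF, 0 °C) then removes both silyl groups, and the route is rejoined at 15.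

The second is step 5. The lithium dialkoxide of 8 may be sluggish or may be enolised by the aryllithium. The fallback sets out from 8 and replaces the polyanion by a neutral, masked lactone. Both hydroxyls are silylated (Me3SiCl, N-methylmorpholine, THF, 0 °C) to give (3S,4R)-4-[(R)-{4-[(tert-butyldimethylsilyl)oxy]-3,5-dimethoxyphenyl}[(trimethylsilyl)oxy]methyl]-3-{[(trimethylsilyl)oxy]methyl}oxolan-2-one F2. This takes up one equivalent of 11 at −78 °C; dilute aqueous citric acid in the work-up cleaves the two trimethylsilyl ethers and opens the lactol, and the route is rejoined at 12.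

The third is step 3. Gaseous formaldehyde can polymerise or react at oxygen, and yields of dianion hydroxymethylations vary. The fallback sets out from 6 and introduces the carbon at the acid oxidation level. The same dianion (LiN(iPr)2, THF, −78 °C) is trapped with CO2 to give (3S,4R)-4-[(R)-{4-[(tert-butyldimethylsilyl)oxy]-3,5-dimethoxyphenyl}(hydroxy)methyl]-2-oxooxolane-3-carboxylic acid F3, whose doubly activated C3 settles trans. The free acid is then reduced chemoselectively beside the lactone with BH3·SMe2 (THF, 0 °C), and the route is rejoined at 8.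

Further compounds
F1 | step 6 | {4-[(tert-butyldimethylsilyl)oxy]-3,5-dimethoxyphenyl}[(3S,4R,5S)-5-{4-[(tert-butyldimethylsilyl)oxy]-3,5-dimethoxyphenyl}-4-(hydroxymethyl)oxolan-3-yl]methanone | COc1cc(C(=O)[C@@H]2CO[C@H](c3cc(OC)c(O[Si](C)(C)C(C)(C)C)c(OC)c3)[C@H]2CO)cc(OC)c1O[Si](C)(C)C(C)(C)C
F2 | step 5 | (3S,4R)-4-[(R)-{4-[(tert-butyldimethylsilyl)oxy]-3,5-dimethoxyphenyl}[(trimethylsilyl)oxy]methyl]-3-{[(trimethylsilyl)oxy]methyl}oxolan-2-one | O=C1[C@H](CO[Si](C)(C)C)[C@H](CO1)[C@@H](O[Si](C)(C)C)c2cc(OC)c(O[Si](C)(C)C(C)(C)C)c(OC)c2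
F3 | step 3 | (3S,4R)-4-[(R)-{4-[(tert-butyldimethylsilyl)oxy]-3,5-dimethoxyphenyl}(hydroxy)methyl]-2-oxooxolane-3-carboxylic acid | O=C1[C@H](C(=O)O)[C@H](CO1)[C@@H](O)c2cc(OC)c(O[Si](C)(C)C(C)(C)C)c(OC)c2
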